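**Strategy.** Numbering the lactone C9 (C=O), C8, C8' and C9' (OCH2), the plan cuts the two benzylic bonds C7–C8 (ring A side) and C7'–C1' (ring B side). C8, C8' and C7' are drawn together as a cyclopropane fused to the γ-lactone, with C8 carrying an extra ester so that both C8 substituents are acceptors. In one flask a ring B arylcopper species opens the cyclopropane at C7' and the C8 enolate so formed is benzylated by the ring A bromide. The precursor is an enantiopure bicyclic lactone ester that already contains C8'. The ring C ketone chain is then joined to C5' of ring B by a stereoconvergent nickel-catalysed arylation.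

Key step: step 5

Assumption: C7''–C9'' and ring C denote the keto-alcohol chain on C5'; the pybox enantiomer used in step 13 is taken to be the one that gives the S configuration at C8'', to be assigned on a model coupling of 21 with a simple ortho-alkoxyarylzinc iodide.

**Step 1**
Reactants: 1 (R)-epichlorohydrin; 2 diethyl malonate
Product: 3 ethyl (1S,5R)-2-oxo-3-oxabicyclo[3.1.0]hexane-1-carboxylate
Conditions: NaOEt, EtOH, 0 °C then reflux
Reagents that add atoms: none
Why: Malonate opens the epoxide at its CH2 terminus, the alkoxide closes a new epoxide by displacing chloride, and 3-exo-tet attack of the malonate carbanion with inversion at the carbinol carbon followed by lactonisation gives the cis-fused product, so C5 of 3 (later C8') derives from the epichlorohydrin stereocentre and C1 follows from the cis ring fusion (tandem alkylation, cyclopropanation and lactonisation).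

**Step 2**
Reactants: 4 4-bromo-2-methoxyphenol (4-bromoguaiacol)
Product: 5 tert-butyl(4-bromo-2-methoxyphenoxy)dimethylsilane
Conditions: TBSCl, imidazole, DMF, 25 °C
Reagents that add atoms: tert-butyldimethylsilyl chloride, C[Si](C)(Cl)C(C)(C)C
Why: Imidazole-promoted O-silylation masks the acidic phenol for Grignard formation with a group that is meant to fall off again under the later decarboxylation conditions (silyl ether protection).

**Step 3**
Reactants: 5 tert-butyl(4-bromo-2-methoxyphenoxy)dimethylsilane
Product: 6 4-(tert-butyldimethylsilyloxy)-3-methoxyphenylmagnesium bromide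
Conditions: Mg turnings, 1,2-dibromoethane (cat.), THF, 25–45 °C
Reagents that add atoms: magnesium, [Mg]
Why: Magnesium inserts into the aryl C–Br bond (Grignard reagent formation), and the aryl silyl and methyl ethers are inert to it.

**Step 4**
Reactants: 7 4-benzyloxy-3-methoxybenzyl alcohol
Product: 8 4-benzyloxy-3-methoxybenzyl bromide
Conditions: PBr3, Et2O, 0 °C
Reagents that add atoms: phosphorus tribromide, BrP(Br)Br
Why: The electron-rich benzylic alcohol is converted into the bromide by nucleophilic substitution of its phosphite ester, and the labile bromide is used directly.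

**Step 5**
Reactants: 3 ethyl (1S,5R)-2-oxo-3-oxabicyclo[3.1.0]hexane-1-carboxylate; 6 4-(tert-butyldimethylsilyloxy)-3-methoxyphenylmagnesium bromide; 8 4-benzyloxy-3-methoxybenzyl bromide
Product: 10 ethyl (3R,4R)-3-(4-benzyloxy-3-methoxybenzyl)-4-[4-(tert-butyldimethylsilyloxy)-3-methoxybenzyl]-2-oxotetrahydrofuran-3-carboxylate, via bromomagnesium enolate 9 (not isolated)
Conditions: 6 (1.2 equiv), CuI (10 mol%), THF, −30 to 0 °C; then 8 (1.5 equiv), DMPU, Bu4NI (cat.), 0 to 40 °C
Reagents that add atoms: none
Why: CuI turns 6 into an arylcopper/magnesium cuprate that attacks the cyclopropane CH2 carbon (C7') of 3 in an SN2-like homoconjugate addition, cleaving the C8–C7' bond that the lactone carbonyl and the ester on C8 polarise and releasing the chelated magnesium enolate 9; DMPU then loosens the chelate so that 9 is C-benzylated by 8. The closest known reaction types are the copper-catalysed Grignard opening of this same bicyclic lactone ester and the alkylation of a malonate-type enolate with a benzylic bromide, here run in sequence in one flask. No ring is closed and the γ-lactone of 3 is kept. C8' is carried over unchanged from 3, and the new quaternary centre C8 is set by substrate control, 8 approaching the planar enolate on the face opposite the C8' arylmethyl group. The step needs attack at the CH2 carbon and not at the ring-fusion CH, which the lower hindrance of the CH2 and the retention of the five-membered lactone secure, and it needs C- over O-alkylation, which the soft benzylic bromide and the stabilised enolate favour. A small excess of 8 covers what residual aryl metal consumes.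

**Step 6**
Reactants: 10 ethyl (3R,4R)-3-(4-benzyloxy-3-methoxybenzyl)-4-[4-(tert-butyldimethylsilyloxy)-3-methoxybenzyl]-2-oxotetrahydrofuran-3-carboxylate
Product: 12 (3R,4R)-3-(4-benzyloxy-3-methoxybenzyl)-4-(4-hydroxy-3-methoxybenzyl)dihydrofuran-2(3H)-one, via decarboxylated silyl ether 11 (not isolated)
Conditions: LiCl, H2O, DMSO, 160 °C; then DBU, 80 °C; 1 M HCl work-up
Reagents that add atoms: none
Why: Chloride dealkylates the ethyl ester and the carboxylate loses CO2 (Krapcho dealkoxycarbonylation), the phenolic silyl ether is cleaved by the hot wet chloride medium and then by DBU, and DBU equilibrates C8 through the enolate to the trans lactone, so C8 is set under thermodynamic control by the C8' substituent.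

**Step 7**
Reactants: 12 (3R,4R)-3-(4-benzyloxy-3-methoxybenzyl)-4-(4-hydroxy-3-methoxybenzyl)dihydrofuran-2(3H)-one
Product: 13 (3R,4R)-3-(4-benzyloxy-3-methoxybenzyl)-4-(4-hydroxy-3-iodo-5-methoxybenzyl)dihydrofuran-2(3H)-one
Conditions: I2, NaHCO3, THF–H2O, 0 to 25 °C
Reagents that add atoms: iodine, II
Why: Electrophilic aromatic iodination proceeds through the ring B phenoxide and can only go to C5', the one free position ortho to the OH (the para position carries C7'), while the benzyl-protected ring A is not activated enough to react with I2 alone.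

**Step 8**
Reactants: 13 (3R,4R)-3-(4-benzyloxy-3-methoxybenzyl)-4-(4-hydroxy-3-iodo-5-methoxybenzyl)dihydrofuran-2(3H)-one
Product: 14 (3R,4R)-3-(4-benzyloxy-3-methoxybenzyl)-4-(4-benzyloxy-3-iodo-5-methoxybenzyl)dihydrofuran-2(3H)-one
Conditions: BnBr, K2CO3, DMF, 25 °C
Reagents that add atoms: benzyl bromide, BrCc1ccccc1
Why: Williamson etherification of the iodophenol removes the acidic proton before the arylzinc reagent is made, and the lactone α-centre is already in its stable trans arrangement.

**Step 9**
Reactants: 4 4-bromo-2-methoxyphenol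
Product: 15 1-benzyloxy-4-bromo-2-methoxybenzene
Conditions: BnBr, K2CO3, DMF, 25 °C
Reagents that add atoms: benzyl bromide, BrCc1ccccc1
Why: Williamson etherification of the phenol gives the ring C building block with the same benzyl protection as rings A and B.

**Step 10**
Reactants: 15 1-benzyloxy-4-bromo-2-methoxybenzene; 16 3-(tert-butyldimethylsilyloxy)propanal
Product: 18 rac-1-(4-benzyloxy-3-methoxyphenyl)-3-(tert-butyldimethylsilyloxy)propan-1-ol, via arylmagnesium bromide 17 (not isolated)
Conditions: Mg, THF, 40 °C; then 16, −78 to 0 °C; aq. NH4Cl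
Reagents that add atoms: none
Why: The aryl Grignard reagent adds to the aldehyde at low temperature faster than it enolises it (Grignard 1,2-addition), and the racemic carbinol centre is removed in the next step.

**Step 11**
Reactants: 18 rac-1-(4-benzyloxy-3-methoxyphenyl)-3-(tert-butyldimethylsilyloxy)propan-1-ol
Product: 19 1-(4-benzyloxy-3-methoxyphenyl)-3-(tert-butyldimethylsilyloxy)propan-1-one
Conditions: MnO2 (activated, excess), CH2Cl2, 25 °C
Reagents that add atoms: none
Why: Activated MnO2 oxidises the electron-rich benzylic alcohol to the aryl ketone under neutral conditions that leave the silyl ether untouched (benzylic alcohol oxidation).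

**Step 12**
Reactants: 19 1-(4-benzyloxy-3-methoxyphenyl)-3-(tert-butyldimethylsilyloxy)propan-1-one
Product: 21 rac-2-bromo-1-(4-benzyloxy-3-methoxyphenyl)-3-(tert-butyldimethylsilyloxy)propan-1-one, via trimethylsilyl enol ether 20 (not isolated)
Conditions: TMSOTf, Et3N, CH2Cl2, 0 °C; crude enol ether, then NBS, THF, −78 to 0 °C
Reagents that add atoms: N-bromosuccinimide, O=C1CCC(=O)N1Br
Why: Soft enolisation gives the silyl enol ether without a free enolate that could expel the β-silyloxy group, and NBS brominates it at the α-carbon (α-halogenation via a silyl enol ether) to give a racemic bromide whose configuration does not matter for step 13.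

**Step 13**
Reactants: 14 (3R,4R)-3-(4-benzyloxy-3-methoxybenzyl)-4-(4-benzyloxy-3-iodo-5-methoxybenzyl)dihydrofuran-2(3H)-one; 21 rac-2-bromo-1-(4-benzyloxy-3-methoxyphenyl)-3-(tert-butyldimethylsilyloxy)propan-1-one
Product: 23 (3R,4R)-3-(4-benzyloxy-3-methoxybenzyl)-4-{4-benzyloxy-3-[(2S)-1-(4-benzyloxy-3-methoxyphenyl)-3-(tert-butyldimethylsilyloxy)-1-oxopropan-2-yl]-5-methoxybenzyl}dihydrofuran-2(3H)-one, via arylzinc iodide 22 (not isolated)
Conditions: Zn dust, LiCl, THF, 50 °C; solution decanted from Zn, then 21 (1.3 equiv), NiCl2·glyme (10 mol%), chiral pybox ligand (13 mol%), glyme–THF, −30 °C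
Reagents that add atoms: none
Why: LiCl-assisted zinc insertion into the aryl iodide tolerates the lactone, and the nickel/pybox catalyst takes both enantiomers of 21 through a common α-keto radical to one arylated ketone (stereoconvergent Negishi α-arylation of a racemic α-bromoketone), so C8'' is set as S by the chiral ligand while the non-basic conditions at −30 °C keep this enolisable centre and the β-silyloxy group intact.

**Step 14**
Reactants: 23 silyl-protected coupling product (see step 13)
Product: 24 (3R,4R)-3-(4-benzyloxy-3-methoxybenzyl)-4-{4-benzyloxy-3-[(2S)-1-(4-benzyloxy-3-methoxyphenyl)-3-hydroxy-1-oxopropan-2-yl]-5-methoxybenzyl}dihydrofuran-2(3H)-one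
Conditions: HF·pyridine, pyridine, THF, 0 to 25 °C
Reagents that add atoms: none
Why: Buffered HF·pyridine cleaves the primary silyl ether under mildly acidic conditions (fluoride-mediated desilylation) that should neither enolise the α-aryl ketone nor trigger β-elimination or retro-aldol cleavage.

**Step 15**
Reactants: 24 tris(benzyl ether) keto alcohol (see step 14)
Product: 25 (3R,4R)-4-{4-hydroxy-3-[(2S)-3-hydroxy-1-(4-hydroxy-3-methoxyphenyl)-1-oxopropan-2-yl]-5-methoxybenzyl}-3-(4-hydroxy-3-methoxybenzyl)dihydrofuran-2(3H)-one (target)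
Conditions: H2 (1 atm), Pd/C (10%), EtOAc, 25 °C
Reagents that add atoms: none
Why: Hydrogenolysis over Pd/C removes the three aryl benzyl ethers under neutral conditions (catalytic O-debenzylation), under which the electron-rich aryl ketone, the lactone and the C8'' centre are expected to stay unchanged.

**Compound list**

1 | (R)-epichlorohydrin | ClC[C@H]1CO1 | starting material
2 | diethyl malonate | CCOC(=O)CC(=O)OCC | starting material
3 | ethyl (1S,5R)-2-oxo-3-oxabicyclo[3.1.0]hexane-1-carboxylate | O=C1OC[C@@H]2C[C@]12C(=O)OCC | intermediate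
4 | 4-bromo-2-methoxyphenol (4-bromoguaiacol) | COc1cc(Br)ccc1O | starting material
5 | tert-butyl(4-bromo-2-methoxyphenoxy)dimethylsilane | COc1cc(Br)ccc1O[Si](C)(C)C(C)(C)C | intermediate
6 | 4-(tert-butyldimethylsilyloxy)-3-methoxyphenylmagnesium bromide | COc1cc([Mg]Br)ccc1O[Si](C)(C)C(C)(C)C | intermediate
7 | 4-benzyloxy-3-methoxybenzyl alcohol | COc1cc(CO)ccc1OCc1ccccc1 | starting material
8 | 4-benzyloxy-3-methoxybenzyl bromide | COc1cc(CBr)ccc1OCc1ccccc1 | intermediate
9 | bromomagnesium enolate of ethyl (4R)-4-[4-(tert-butyldimethylsilyloxy)-3-methoxybenzyl]-2-oxotetrahydrofuran-3-carboxylate | CCOC(=O)C1=C(O[Mg]Br)OC[C@@H]1Cc1ccc(O[Si](C)(C)C(C)(C)C)c(OC)c1 | intermediate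
10 | ethyl (3R,4R)-3-(4-benzyloxy-3-methoxybenzyl)-4-[4-(tert-butyldimethylsilyloxy)-3-methoxybenzyl]-2-oxotetrahydrofuran-3-carboxylate | COc1cc(C[C@@]2(C(=O)OCC)C(=O)OC[C@@H]2Cc2ccc(O[Si](C)(C)C(C)(C)C)c(OC)c2)ccc1OCc1ccccc1 | intermediate
11 | (3RS,4R)-3-(4-benzyloxy-3-methoxybenzyl)-4-[4-(tert-butyldimethylsilyloxy)-3-methoxybenzyl]dihydrofuran-2(3H)-one | COc1cc(CC2C(=O)OC[C@@H]2Cc2ccc(O[Si](C)(C)C(C)(C)C)c(OC)c2)ccc1OCc1ccccc1 | intermediate
12 | (3R,4R)-3-(4-benzyloxy-3-methoxybenzyl)-4-(4-hydroxy-3-methoxybenzyl)dihydrofuran-2(3H)-one | COc1cc(C[C@H]2C(=O)OC[C@@H]2Cc2ccc(O)c(OC)c2)ccc1OCc1ccccc1 | intermediate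
13 | (3R,4R)-3-(4-benzyloxy-3-methoxybenzyl)-4-(4-hydroxy-3-iodo-5-methoxybenzyl)dihydrofuran-2(3H)-one | COc1cc(C[C@H]2C(=O)OC[C@@H]2Cc2cc(I)c(O)c(OC)c2)ccc1OCc1ccccc1 | intermediate
14 | (3R,4R)-3-(4-benzyloxy-3-methoxybenzyl)-4-(4-benzyloxy-3-iodo-5-methoxybenzyl)dihydrofuran-2(3H)-one | COc1cc(C[C@H]2C(=O)OC[C@@H]2Cc2cc(I)c(OCc3ccccc3)c(OC)c2)ccc1OCc1ccccc1 | intermediate
15 | 1-benzyloxy-4-bromo-2-methoxybenzene | COc1cc(Br)ccc1OCc1ccccc1 | intermediate
16 | 3-(tert-butyldimethylsilyloxy)propanal | O=CCCO[Si](C)(C)C(C)(C)C | starting material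
17 | 4-benzyloxy-3-methoxyphenylmagnesium bromide | COc1cc([Mg]Br)ccc1OCc1ccccc1 | intermediate
18 | rac-1-(4-benzyloxy-3-methoxyphenyl)-3-(tert-butyldimethylsilyloxy)propan-1-ol | COc1cc(C(O)CCO[Si](C)(C)C(C)(C)C)ccc1OCc1ccccc1 | intermediate
19 | 1-(4-benzyloxy-3-methoxyphenyl)-3-(tert-butyldimethylsilyloxy)propan-1-one | COc1cc(C(=O)CCO[Si](C)(C)C(C)(C)C)ccc1OCc1ccccc1 | intermediate
20 | (Z)-trimethylsilyl enol ether of 19 | COc1cc(/C(O[Si](C)(C)C)=C/CO[Si](C)(C)C(C)(C)C)ccc1OCc1ccccc1 | intermediate
21 | rac-2-bromo-1-(4-benzyloxy-3-methoxyphenyl)-3-(tert-butyldimethylsilyloxy)propan-1-one | COc1cc(C(=O)C(Br)CO[Si](C)(C)C(C)(C)C)ccc1OCc1ccccc1 | intermediate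
22 | arylzinc iodide from 14 (ZnI in place of I at C5') | COc1cc(C[C@H]2C(=O)OC[C@@H]2Cc2cc([Zn]I)c(OCc3ccccc3)c(OC)c2)ccc1OCc1ccccc1 | intermediate
23 | (3R,4R)-3-(4-benzyloxy-3-methoxybenzyl)-4-{4-benzyloxy-3-[(2S)-1-(4-benzyloxy-3-methoxyphenyl)-3-(tert-butyldimethylsilyloxy)-1-oxopropan-2-yl]-5-methoxybenzyl}dihydrofuran-2(3H)-one | COc1cc(C[C@H]2C(=O)OC[C@@H]2Cc2cc(OC)c(OCc3ccccc3)c([C@@H](CO[Si](C)(C)C(C)(C)C)C(=O)c3ccc(OCc4ccccc4)c(OC)c3)c2)ccc1OCc1ccccc1 | intermediate
24 | (3R,4R)-3-(4-benzyloxy-3-methoxybenzyl)-4-{4-benzyloxy-3-[(2S)-1-(4-benzyloxy-3-methoxyphenyl)-3-hydroxy-1-oxopropan-2-yl]-5-methoxybenzyl}dihydrofuran-2(3H)-one | COc1cc(C[C@H]2C(=O)OC[C@@H]2Cc2cc(OC)c(OCc3ccccc3)c([C@@H](CO)C(=O)c3ccc(OCc4ccccc4)c(OC)c3)c2)ccc1OCc1ccccc1 | intermediate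
25 | (3R,4R)-4-{4-hydroxy-3-[(2S)-3-hydroxy-1-(4-hydroxy-3-methoxyphenyl)-1-oxopropan-2-yl]-5-methoxybenzyl}-3-(4-hydroxy-3-methoxybenzyl)dihydrofuran-2(3H)-one | COc1cc(C[C@H]2C(=O)OC[C@@H]2Cc2cc(OC)c(O)c([C@@H](CO)C(=O)c3ccc(O)c(OC)c3)c2)ccc1O | target

**Totals.** Total step count: 15. Longest linear sequence: 9 steps (steps 2, 3, 5, 6, 7, 8, 13, 14, 15).

**Steps most likely to fail**

1. Step 13. What may go wrong: slow transfer of the ortho-benzyloxy aryl group from zinc to nickel, loss of the β-silyloxy group by elimination from the organonickel or enolate stage, or weak catalyst control at C8''. The fallback sets out from 14 and comes back at 24, building C8'' with an auxiliary instead of a catalyst. Palladium-catalysed coupling of 14 with commercial 2-tert-butoxy-2-oxoethylzinc chloride (Pd(dba)2, Q-Phos, THF) should give the tert-butyl arylacetate F1. TFA in CH2Cl2 then gives the arylacetic acid F2. Activation with pivaloyl chloride/Et3N and reaction with (R)-4-benzyl-2-oxazolidinone/LiCl gives the N-acyl oxazolidinone F3. Its titanium enolate (TiCl4, i-Pr2NEt, CH2Cl2, 0 °C) is hydroxymethylated with s-trioxane/TiCl4 on the face away from the auxiliary benzyl group to give the (S)-β-hydroxy imide F4. LiSEt in THF at 0 °C displaces the auxiliary to give the S-ethyl thioester F5. A Liebeskind–Srogl coupling of F5 with commercial 4-benzyloxy-3-methoxyphenylboronic acid (Pd2(dba)3, tri(2-furyl)phosphine, Cu(thiophene-2-carboxylate), THF, 50 °C) forms the aryl ketone under neutral conditions and gives 24.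

2. Step 5. What may go wrong: sluggish C-alkylation of the chelated magnesium enolate and consumption of 8 by residual arylmagnesium or arylcopper species. The fallback sets out from 3 and 6 and comes back at 10, separating the two bond formations. The ring opening alone (CuI, THF, −30 °C), quenched with aqueous NH4Cl, should give the α-carbethoxy lactone F6. Its sodium enolate (NaH, DMF, 0 °C) is then benzylated with 8 as an ordinary malonate-type alkylation to give 10.

3. Step 6. What may go wrong: slow dealkoxycarbonylation at the quaternary carbon, or incomplete cis-to-trans equilibration at C8. The fallback sets out from 10 and comes back at 12, replacing the halide-mediated dealkylation by hydrolysis and thermal decarboxylation. Saponification with KOH in aqueous ethanol at reflux (which also opens the lactone and removes the silyl group) and acidification to re-close the lactone give the lactone carboxylic acid F7. Heating F7 in toluene/pyridine at 110 °C expels CO2, and DBU equilibration gives 12.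

**Further compounds**

F1 | step 13 | tert-butyl arylacetate: 14 with CH2CO2t-Bu in place of iodine at C5' | COc1cc(C[C@H]2C(=O)OC[C@@H]2Cc2cc(CC(=O)OC(C)(C)C)c(OCc3ccccc3)c(OC)c2)ccc1OCc1ccccc1
F2 | step 13 | arylacetic acid: 14 with CH2CO2H in place of iodine at C5' | COc1cc(C[C@H]2C(=O)OC[C@@H]2Cc2cc(CC(=O)O)c(OCc3ccccc3)c(OC)c2)ccc1OCc1ccccc1
F3 | step 13 | N-acyl oxazolidinone of F2 with (R)-4-benzyl-2-oxazolidinone | COc1cc(C[C@H]2C(=O)OC[C@@H]2Cc2cc(CC(=O)N3[C@H](Cc4ccccc4)COC3=O)c(OCc3ccccc3)c(OC)c2)ccc1OCc1ccccc1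
F4 | step 13 | (S)-β-hydroxy imide: F3 with CH2OH on the α-carbon (C8'') | COc1cc(C[C@H]2C(=O)OC[C@@H]2Cc2cc(OC)c(OCc3ccccc3)c([C@@H](CO)C(=O)N3[C@H](Cc4ccccc4)COC3=O)c2)ccc1OCc1ccccc1
F5 | step 13 | S-ethyl (S)-3-hydroxy-2-arylpropanethioate: F4 with SEt in place of the auxiliary | COc1cc(C[C@H]2C(=O)OC[C@@H]2Cc2cc(OC)c(OCc3ccccc3)c([C@@H](CO)C(=O)SCC)c2)ccc1OCc1ccccc1
F6 | step 5 | ethyl (4R)-4-[4-(tert-butyldimethylsilyloxy)-3-methoxybenzyl]-2-oxotetrahydrofuran-3-carboxylate (C3 epimers) | CCOC(=O)C1C(=O)OC[C@@H]1Cc1ccc(O[Si](C)(C)C(C)(C)C)c(OC)c1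
F7 | step 6 | (4R)-3-(4-benzyloxy-3-methoxybenzyl)-4-(4-hydroxy-3-methoxybenzyl)-2-oxotetrahydrofuran-3-carboxylic acid (C3 epimers) | COc1cc(CC2(C(=O)O)C(=O)OC[C@@H]2Cc2ccc(O)c(OC)c2)ccc1OCc1ccccc1
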